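**Your hunch.** One equivalent of nucleophile cannot, as you hoped, turn the whole of the electrophile into target here, as long as each acid set free takes a nucleophile with it.

all flasks: electrophile 0.35 M
- south-east: nucleophile 1 equiv (fed, over 5.0 min); free base 3.7 equiv; run made earlier
- north-east: nucleophile 1 equiv (fed, over 5.0 min); free base 7.1 equiv; run made earlier
- midnight: nucleophile 1.00 equiv (fed, over 5.0 min); free base 4.50 equiv; time 40 min
- noon: nucleophile 1.00 equiv (fed, over 5.0 min); free base 3.00 equiv; time 40 min

| run | time / min | electrophile / % | target / % |
|---|---|---|---|
| south-east | 3.00 | 94.7 | 6.9 |
| south-east | 6.00 | 79.9 | 18.0 |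
| south-east | 10.0 | 66.3 | 27.0 |
| south-east | 12.0 | 61.6 | 28.2 |
| south-east | 15.0 | 56.1 | 28.4 |
| south-east | 20.0 | 49.8 | 29.3 |
| north-east | 1.33 | 98.5 | 2.3 |
| north-east | 4.00 | 89.9 | 9.4 |
| north-east | 8.00 | 72.1 | 21.9 |
| north-east | 10.0 | 67.3 | 25.8 |
| north-east | 15.0 | 57.4 | 29.8 |
| north-east | 20.0 | 49.7 | 29.5 |

(each reading ± 0.5 percentage points)

1. part of the electrophile that has reacted at the end, midnight
2. part of the electrophile that has reacted at the end, noon
3. what raising the equivalents of free base from its lowest to its highest value here does to the part of the electrophile that has reacted (changes below 5 percentage points count as none) (no change / it falls / it rises)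

- in percentages every species weighs as the electrophile in it: one side product counts as two
- steps thought possible: electrophile + nucleophile -> acid set free + target; nucleophile + acid set free <-> protonated nucleophile; acid set free + free base <-> salt of the base; target <-> isomer of the product; electrophile + target -> side product

**The ceiling.** Compare the earlier runs at 20.0 min: the south-east run, with 3.7 equiv of free base, holds 49.8% electrophile, and the north-east run, with 7.1 equiv, holds 49.7%. The free base shows no effect there, so I let the acid go to the nucleophile. Each turn of the main step then costs two nucleophiles, one spent and one protonated. I call the resulting limit the ceiling, 50.0% of the electrophile, which is half the nucleophile charged, the limiting reagent.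

**My number.** Past the ceiling, electrophile is lost by meeting target. The south-east balance lacks 20.9% at 20.0 min. If that is all side product, which counts two, the ceiling plus half of it gives 60.5%. If the same loss comes again by 40 min, I get 70.9%. I commit to the middle, 65.7%, for both flasks.

**The forecast.** It says 67% (62% to 72%) for midnight and 67% (61% to 72%) for noon, with no change, slightly above mine, reasoning that “the free base appears not to take up the acid”.

**The result.** The flask gives 64.0% at midnight and 63.6% at noon, so no change, a change of 0.42 percentage points. Noon ends with 28.6% side product, and the ceiling plus half of that is 64.3%.

    electrophile + nucleophile → acid set free + target (k = 0.00380 L mol⁻¹ s⁻¹)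
    nucleophile + acid set free ⇌ protonated nucleophile, settled at all times (K = 3600 L mol⁻¹)
    acid set free + free base ⇌ salt of the base, settled at all times (K = 6.70 L mol⁻¹)
    target ⇌ isomer of the product (K = 2.20, k = 2.30 × 10⁻⁴ s⁻¹)
    electrophile + target → side product (k = 0.00140 L mol⁻¹ s⁻¹)

**Second flask.** With 1.70 equiv of nucleophile and noon's other charges, the ceiling rises to 85.0%. The computed flask gives 87.3%, with 12.7% electrophile left, and that stands above the top of the forecast's noon range, 72%, so with this charge that range would be wrong.

The readings were generated by integration for an exercise; noise was put on by code.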